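Same recipe, two clocks.

| setting | birch | elm |
|---|---|---|
| free monomer | 1.5 M | 1.5 M |
| initiator | 18 mM | 18 mM |
| time | 15 min | 4.0 min |

    2 growing radical → dead chain (k1 = 5 × 10⁶ M⁻¹ s⁻¹)
    initiator → 2 initiating radical (k2 = 1.84 × 10⁻⁴ s⁻¹)
    free monomer + initiating radical → growing radical + monomer in chains (k3 = 49200 M⁻¹ s⁻¹)
    free monomer + growing radical → monomer in chains + growing radical, rate k4*[growing radical]*[free monomer] (k4 = 1470 M⁻¹ s⁻¹)

- two of one species on the left: rate k times its square, two consumed each time
- the average divides the monomer in chains by the number of chains, living and dead together; two radicals that join make one chain
- run time (birch): 15 min

1. which of the two ends with the longer chains by the average number of monomer units in a chain (living and dead chains, two that joined counted as one) ("neither" if they lie within 10 %) (birch / elm / neither)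
2. average number of monomer units in a chain (living and dead chains, two that joined counted as one) at the end, birch
3. average number of monomer units in a chain (living and dead chains, two that joined counted as one) at the end, elm

I climbed the ladder from the fastest rung. Write kd, kt and kp for the constants of the initiator step, the joining step and the growth step, and L for the growing radical. An initiating radical meets free monomer within about 1.36 × 10⁻⁵ s. Radical birth from initiator then balances loss by joining, the factor 2 standing on both sides, so L = √(kd[initiator]/kt) = 8.14 × 10⁻⁷ M. Joining reaches that balance in about 0.123 s, far sooner than free monomer moves, with its pseudo-first-order time 1/(kp L) = 13.9 min. The initiator is slowest, with a half-life of 62.8 min; birch stops well inside that, so I held L at its starting value.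

One initiator spent gives two radicals, and two radicals make one chain, so chains follow the initiator spent; L itself is far less than the chains I reckoned for the end of elm. I carried the birth length ν, the monomer taken up per chain born at that moment, kp L[free monomer]/(kd[initiator]), which at the start is 542. The chain average is the mean of ν over the chains born, and ν drifts down because free monomer falls sooner than the initiator.

For birch I got 65.9 % conversion and 2.75 mM of chains, so an average of 360. For elm, stopped at 4.0 min, I got 25.0 % and 0.778 mM, so 481, longer by more than the margin of 10 %.

The forecast named elm, with 352 for birch and 477 for elm, on this ground: “monomer runs down while chains keep forming”.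

The flasks gave elm as the longer, with 478 for elm and 353 for birch. Elm ended with 75.2 % of its free monomer left and L at 7.96 × 10⁻⁷ M. That puts ν at 417 at the end of elm, and the mean of its starting and final ν is 479. The same flask as elm, read at 1.0 min, had ν at 507, which gives a mean of 524 against an average chain of 524.

All constants are invented, and the outcome is calculated.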